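**Plan**
- Retrosynthesis: the O11–C11a bond (ring C) is cut first, then all of ring D at C10a–C10, C9–C8 and C10a–C6b. This leads back to a dienyl diazoketone carrying rings A, B and E, and to methoxyacetylene. The side chain is cut at its C=C bond and at the diazo carbon, ring B at O5–C6 and C6a–C11a (acrolein), and ring E at its aryl–C and O–CMe2 bonds (prenal).
- Enabling feature: ring D is a benzene ring whose oxygen on C10a and methoxy on C9 are meta, with C6b ortho to C10a and C7, C8 and C10 unsubstituted. A vinylketene and an alkoxyacetylene assemble exactly this resorcinol monoether pattern.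
- Forward order: ring A is bought as phloroglucinaldehyde; then ring E (chromenylation, hydrogenation), ring B (oxa-Michael/aldol), the diazo enone chain, ring D (benzannulation) and ring C (oxidative phenol capture).
- Stereochemistry: C6a is set by asymmetric hydrogenation of the 2H-chromene-3-carboxylic acid; C11a follows from C6a because the B/C junction can only close cis.

Key step: step 11

Locants: tricyclic intermediates are named as pyrano[2,3-f]chromenes, in which O1–C2(Me2)–C3–C4 is ring E, C5 carries the silyloxy group, O7–C8–C9–C10 is ring B, C9 becomes C6a and C10 becomes C11a; "Chr" stands for the (9S)-2,2-dimethyl-5-[(triisopropylsilyl)oxy]-3,4,9,10-tetrahydro-2H,8H-pyrano[2,3-f]chromen-9-yl group.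

Assumption: by analogy with simple (E)-2-alkylalk-2-enoic acids, the (S)-configured H8-BINAP complex is taken to give the (9R) acid 10; if a trial run shows the opposite sense, the mirror-image ligand is used and nothing else changes.

**Step 1**
Reactants: 1 phloroglucinaldehyde (2,4,6-trihydroxybenzaldehyde)
Product: 2 mono-silyl ether (2,6-dihydroxy-4-[(triisopropylsilyl)oxy]benzaldehyde)
Conditions: TIPSCl (1.0 equiv), imidazole, DMF, −20 °C to 0 °C
Reagents that add atoms: triisopropylsilyl chloride, CC(C)[Si](Cl)(C(C)C)C(C)C
Why: Base-mediated O-silylation should go to the 4-hydroxyl, which is para to the formyl group (most acidic), not held in an intramolecular hydrogen bond and the only hydroxyl not flanked by the aldehyde, so one equivalent of the bulky chlorosilane is expected to leave both ortho hydroxyls free.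

**Step 2**
Reactants: 2 mono-silyl ether; 3 prenal (3-methylbut-2-enal)
Product: 5 chromene salicylaldehyde (7-hydroxy-2,2-dimethyl-5-[(triisopropylsilyl)oxy]-2H-chromene-8-carbaldehyde), via ortho-quinone methide 4 (not isolated)
Conditions: 3 (1.2 equiv), ethylenediammonium diacetate (10 mol%), toluene, 80 °C
Reagents that add atoms: none
Why: The amine-salt-catalysed formal [3+3] chromenylation (Knoevenagel-type condensation at the ring carbon next to a free hydroxyl, then oxa-6π electrocyclisation of the ortho-quinone methide) can close only onto an ortho hydroxyl because O4 is blocked, and the two ortho hydroxyls are equivalent, so a single regioisomer should result.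

**Step 3**
Reactants: 5 chromene salicylaldehyde
Product: 6 chroman salicylaldehyde (7-hydroxy-2,2-dimethyl-5-[(triisopropylsilyl)oxy]chromane-8-carbaldehyde)
Conditions: H2 (1 atm), 10% Pd/C, EtOAc, rt
Reagents that add atoms: none
Why: Heterogeneous hydrogenation should saturate the cis-disubstituted styrene-type double bond of ring E much faster than it touches the electron-rich, hydrogen-bonded aryl aldehyde or the aryl silyl ether.

**Step 4**
Reactants: 6 chroman salicylaldehyde; 7 acrolein (prop-2-enal)
Product: 8 tricyclic enal (2,2-dimethyl-5-[(triisopropylsilyl)oxy]-3,4-dihydro-2H,8H-pyrano[2,3-f]chromene-9-carbaldehyde)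
Conditions: 7 (3 equiv), K2CO3, 1,4-dioxane, reflux
Reagents that add atoms: none
Why: Domino oxa-Michael addition/intramolecular aldol condensation of the phenoxide with acrolein forms O7–C8 and C9–C10 and closes ring B as a 2H-chromene-3-carbaldehyde, the intramolecular aldol step making up for the low electrophilicity of the doubly ortho-oxygenated aldehyde.

**Step 5**
Reactants: 8 tricyclic enal
Product: 9 chromene acid (2,2-dimethyl-5-[(triisopropylsilyl)oxy]-3,4-dihydro-2H,8H-pyrano[2,3-f]chromene-9-carboxylic acid)
Conditions: NaClO2, NaH2PO4, 2-methylbut-2-ene (excess), t-BuOH/THF/H2O, 0 °C to rt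
Reagents that add atoms: sodium chlorite, [Na+].[O-]Cl=O
Why: Pinnick oxidation converts the enal into the acid without touching the trisubstituted alkene, the alkene scavenger removing hypochlorous acid before it can chlorinate ring A.

**Step 6**
Reactants: 9 chromene acid
Product: 10 (9R)-chroman acid ((9R)-2,2-dimethyl-5-[(triisopropylsilyl)oxy]-3,4,9,10-tetrahydro-2H,8H-pyrano[2,3-f]chromene-9-carboxylic acid)
Conditions: Ru(OAc)2[(S)-H8-BINAP] (1 mol%), H2 (10 atm), MeOH, 30 °C
Reagents that add atoms: none
Why: Carboxylate-directed asymmetric hydrogenation with a divalent ruthenium biaryl-diphosphine dicarboxylate is established for α-substituted cinnamic-type acids, including 2H-chromene-3-carboxylic acids, and delivers hydrogen to one face of the C9=C10 bond inside the chiral pocket, which sets C9 (later C6a) as (R) with the ligand antipode chosen as stated above.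

**Step 7**
Reactants: 10 (9R)-chroman acid
Product: 11 (9S)-alcohol ([(9S)-2,2-dimethyl-5-[(triisopropylsilyl)oxy]-3,4,9,10-tetrahydro-2H,8H-pyrano[2,3-f]chromen-9-yl]methanol)
Conditions: BH3·SMe2, THF, 0 °C to rt; aqueous work-up
Reagents that add atoms: none
Why: Borane reduces the carboxylic acid chemoselectively under non-basic conditions, so the α-stereocentre is not epimerised (the descriptor changes only through the priority rules) and the aryl silyl ether survives.

**Step 8**
Reactants: 11 (9S)-alcohol; 12 ylide (1-(triphenylphosphoranylidene)propan-2-one)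
Product: 14 (E)-enone ((3E)-4-Chr-but-3-en-2-one), via aldehyde 13 (not isolated)
Conditions: Dess–Martin periodinane (1.2 equiv), CH2Cl2, 0 °C to rt; then 12 (2 equiv), 40 °C
Reagents that add atoms: none
Why: Dess–Martin oxidation followed in the same flask by Wittig olefination with the acetyl-stabilised ylide (tandem oxidation–Wittig) should give the (E)-enone under base-free conditions that neither epimerise the α-stereocentre of the aldehyde nor trigger β-elimination of the ring oxygen.

**Step 9**
Reactants: 14 (E)-enone
Product: 16 α'-diazo enone ((3E)-1-diazo-4-Chr-but-3-en-2-one), via trifluoroacetyl diketone 15 (not isolated)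
Conditions: LiN(SiMe3)2, THF, −78 °C; CF3CO2CH2CF3, −78 °C; cold dilute aq. HCl; then MsN3, Et3N, H2O (1 equiv), MeCN, rt
Reagents that add atoms: methanesulfonyl azide, CS(=O)(=O)N=[N+]=[N-] (the two diazo nitrogens of 16); 2,2,2-trifluoroethyl trifluoroacetate, O=C(OCC(F)(F)F)C(F)(F)F (the trifluoroacetyl group carried only by 15)
Why: In this detrifluoroacetylative diazo transfer, kinetic deprotonation at the α'-methyl group (not at the γ-CH stereocentre) and Claisen trifluoroacetylation give an activated 1,3-diketone that accepts the diazo group from the sulfonyl azide and then loses the trifluoroacetyl group as the sulfonamide, the standard entry to α'-diazo enones for which the acid chloride/diazomethane route is unsuitable.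

**Step 10**
Reactants: 17 chloroacetal (2-chloro-1,1-dimethoxyethane)
Product: 19 methoxyacetylene (methoxyethyne), via sodium methoxyacetylide 18 (not isolated)
Conditions: NaNH2 (3 equiv), liquid NH3, −33 °C; then cold H2O, −70 °C to rt; distilled into cold ClCH2CH2Cl and used as a solution
Reagents that add atoms: sodium amide, [NH2-].[Na+] (the sodium of 18 only)
Why: Sodium amide effects two successive eliminations from the chloroacetal (methanol, then hydrogen chloride) and deprotonates the alkyne, so that protonation of the acetylide on quenching releases the volatile alkoxyacetylene, a long-established preparation.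

**Step 11**
Reactants: 16 α'-diazo enone; 19 methoxyacetylene
Product: 24 isoflavan silyl ether (5-methoxy-2-Chr-phenol), via vinylketene 20 (not isolated), via alkenylcyclobutenone 21 (not isolated), via dienylketene 22 (not isolated), via cyclohexadienone 23 (not isolated)
Conditions: 19 (5 equiv), ClCH2CH2Cl, hν (300 nm, Pyrex), 0–10 °C, sealed vessel; then 80 °C
Reagents that add atoms: none
Why: Light expels dinitrogen from 16 and the alkenyl group migrates (photochemical Wolff rearrangement) to give vinylketene 20, whose electrophilic carbonyl carbon bonds to the unsubstituted, nucleophilic carbon of 19 while the ketene α-carbon bonds to the methoxy-bearing carbon in a [2+2] cycloaddition (C10a–C10 and C9–C8) that gives cyclobutenone 21. Conrotatory 4π ring opening of 21, thermal and in part photochemical, gives dienylketene 22; disrotatory 6π electrocyclisation then forms C10a–C6b and closes the six-membered ring D as cyclohexadienone 23, which tautomerises to phenol 24. The closest known reaction type is the Danheiser benzannulation in its diazoketone form with heteroatom-substituted alkynes. No stereocentre is created, and C9 is only allylic to the reacting π system, so its configuration is carried through unchanged. The selectivity required is the regiochemistry of the [2+2] step, which the polarisation of the ynol ether secures and which places the methoxy group meta to the new hydroxyl and para to the chroman; the fivefold excess of 19 is meant to outrun acylation of the product phenol by 20, and irradiation at 300 nm should spare the ring A chromophore.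

**Step 12**
Reactants: 24 isoflavan silyl ether
Product: 25 isoflavan diphenol ((9S)-9-(2-hydroxy-4-methoxyphenyl)-2,2-dimethyl-3,4,9,10-tetrahydro-2H,8H-pyrano[2,3-f]chromen-5-ol)
Conditions: Bu4NF (1.1 equiv), AcOH (1.1 equiv), THF, 0 °C
Reagents that add atoms: none
Why: Fluoride cleaves the aryl silicon–oxygen bond selectively, and buffering with acetic acid keeps the two electron-rich phenols protonated and away from air oxidation.

**Step 13**
Reactants: 25 isoflavan diphenol
Product: 27 target pterocarpan ((6aS,11aS)-3-hydroxy-9-methoxypterocarpan with a 2,2-dimethyl-3,4-dihydro-2H-pyran ring fused at C1–C2 and its oxygen on C1), via para-quinone methide 26 (not isolated)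
Conditions: DDQ (1.0 equiv, added slowly), CH2Cl2, −20 °C to 0 °C
Reagents that add atoms: none
Why: Quinone dehydrogenation of the 4-alkylphenol unit of ring A should give the para-quinone methide at C10 (para-quinone methides are generally favoured over ortho ones, and phenol oxidation is far faster at this temperature than hydride abstraction next to aryl ethers), and 5-exo-trig addition of the 2'-hydroxyl to the methide carbon closes ring C and restores ring A, the known oxidative cyclisation of 2'-hydroxyisoflavans to pterocarpans, in which the phenol tethered to C6a can reach C11a only from the face that gives the cis B/C fusion, so that C11a follows C6a as (S).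

**Compound list**
1 | 2,4,6-trihydroxybenzaldehyde | O=Cc1c(O)cc(O)cc1O | starting material
2 | 2,6-dihydroxy-4-[(triisopropylsilyl)oxy]benzaldehyde | O=Cc1c(O)cc(O[Si](C(C)C)(C(C)C)C(C)C)cc1O | intermediate
3 | 3-methylbut-2-enal (prenal) | CC(C)=CC=O | starting material
4 | 2-hydroxy-5-(3-methylbut-2-en-1-ylidene)-6-oxo-4-[(triisopropylsilyl)oxy]cyclohexa-1,3-diene-1-carbaldehyde (ortho-quinone methide) | O=CC1=C(O)C=C(O[Si](C(C)C)(C(C)C)C(C)C)C(=CC=C(C)C)C1=O | intermediate
5 | 7-hydroxy-2,2-dimethyl-5-[(triisopropylsilyl)oxy]-2H-chromene-8-carbaldehyde | O=Cc1c(O)cc(O[Si](C(C)C)(C(C)C)C(C)C)c2C=CC(C)(C)Oc12 | intermediate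
6 | 7-hydroxy-2,2-dimethyl-5-[(triisopropylsilyl)oxy]chromane-8-carbaldehyde | O=Cc1c(O)cc(O[Si](C(C)C)(C(C)C)C(C)C)c2CCC(C)(C)Oc12 | intermediate
7 | prop-2-enal (acrolein) | C=CC=O | starting material
8 | 2,2-dimethyl-5-[(triisopropylsilyl)oxy]-3,4-dihydro-2H,8H-pyrano[2,3-f]chromene-9-carbaldehyde | O=CC1=Cc2c(cc(O[Si](C(C)C)(C(C)C)C(C)C)c3CCC(C)(C)Oc23)OC1 | intermediate
9 | 2,2-dimethyl-5-[(triisopropylsilyl)oxy]-3,4-dihydro-2H,8H-pyrano[2,3-f]chromene-9-carboxylic acid | OC(=O)C1=Cc2c(cc(O[Si](C(C)C)(C(C)C)C(C)C)c3CCC(C)(C)Oc23)OC1 | intermediate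
10 | (9R)-2,2-dimethyl-5-[(triisopropylsilyl)oxy]-3,4,9,10-tetrahydro-2H,8H-pyrano[2,3-f]chromene-9-carboxylic acid | OC(=O)[C@@H]1Cc2c(cc(O[Si](C(C)C)(C(C)C)C(C)C)c3CCC(C)(C)Oc23)OC1 | intermediate
11 | [(9S)-2,2-dimethyl-5-[(triisopropylsilyl)oxy]-3,4,9,10-tetrahydro-2H,8H-pyrano[2,3-f]chromen-9-yl]methanol | OC[C@@H]1Cc2c(cc(O[Si](C(C)C)(C(C)C)C(C)C)c3CCC(C)(C)Oc23)OC1 | intermediate
12 | 1-(triphenylphosphoranylidene)propan-2-one | CC(=O)C=P(c1ccccc1)(c1ccccc1)c1ccccc1 | starting material
13 | (9R)-2,2-dimethyl-5-[(triisopropylsilyl)oxy]-3,4,9,10-tetrahydro-2H,8H-pyrano[2,3-f]chromene-9-carbaldehyde | O=C[C@@H]1Cc2c(cc(O[Si](C(C)C)(C(C)C)C(C)C)c3CCC(C)(C)Oc23)OC1 | intermediate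
14 | (3E)-4-Chr-but-3-en-2-one | CC(=O)/C=C/[C@@H]1Cc2c(cc(O[Si](C(C)C)(C(C)C)C(C)C)c3CCC(C)(C)Oc23)OC1 | intermediate
15 | (5E)-1,1,1-trifluoro-6-Chr-hex-5-ene-2,4-dione | O=C(CC(=O)C(F)(F)F)/C=C/[C@@H]1Cc2c(cc(O[Si](C(C)C)(C(C)C)C(C)C)c3CCC(C)(C)Oc23)OC1 | intermediate
16 | (3E)-1-diazo-4-Chr-but-3-en-2-one | [N-]=[N+]=CC(=O)/C=C/[C@@H]1Cc2c(cc(O[Si](C(C)C)(C(C)C)C(C)C)c3CCC(C)(C)Oc23)OC1 | intermediate
17 | 2-chloro-1,1-dimethoxyethane (chloroacetaldehyde dimethyl acetal) | COC(CCl)OC | starting material
18 | sodium methoxyacetylide (sodium 2-methoxyethyn-1-ide) | [Na+].[C-]#COC | intermediate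
19 | methoxyethyne (methoxyacetylene) | COC#C | intermediate
20 | (3E)-4-Chr-buta-1,3-dien-1-one (vinylketene) | O=C=C/C=C/[C@@H]1Cc2c(cc(O[Si](C(C)C)(C(C)C)C(C)C)c3CCC(C)(C)Oc23)OC1 | intermediate
21 | 3-methoxy-4-[(E)-2-Chr-ethenyl]cyclobut-2-en-1-one (C4 epimers) | COC1=CC(=O)C1/C=C/[C@@H]1Cc2c(cc(O[Si](C(C)C)(C(C)C)C(C)C)c3CCC(C)(C)Oc23)OC1 | intermediate
22 | (3E,5E)-3-methoxy-6-Chr-hexa-1,3,5-trien-1-one (dienylketene) | O=C=C/C(OC)=C\C=C\[C@@H]1Cc2c(cc(O[Si](C(C)C)(C(C)C)C(C)C)c3CCC(C)(C)Oc23)OC1 | intermediate
23 | 3-methoxy-6-Chr-cyclohexa-2,4-dien-1-one (C6 epimers) | COC1=CC(=O)C(C=C1)[C@@H]1Cc2c(cc(O[Si](C(C)C)(C(C)C)C(C)C)c3CCC(C)(C)Oc23)OC1 | intermediate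
24 | 5-methoxy-2-Chr-phenol (2'-hydroxy-4'-methoxy isoflavan of rings A, B, D and E, silyl ether) | COc1ccc(c(O)c1)[C@@H]1Cc2c(cc(O[Si](C(C)C)(C(C)C)C(C)C)c3CCC(C)(C)Oc23)OC1 | intermediate
25 | (9S)-9-(2-hydroxy-4-methoxyphenyl)-2,2-dimethyl-3,4,9,10-tetrahydro-2H,8H-pyrano[2,3-f]chromen-5-ol | COc1ccc(c(O)c1)[C@@H]1Cc2c(cc(O)c3CCC(C)(C)Oc23)OC1 | intermediate
26 | (9S)-9-(2-hydroxy-4-methoxyphenyl)-2,2-dimethyl-3,4,8,9-tetrahydro-2H,5H-pyrano[2,3-f]chromen-5-one (para-quinone methide) | COc1ccc(c(O)c1)[C@@H]1C=C2C(=CC(=O)C3=C2OC(C)(C)CC3)OC1 | intermediate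
27 | (6aS,11aS)-3-hydroxy-9-methoxypterocarpan with a 2,2-dimethyl-3,4-dihydro-2H-pyran ring fused at C1–C2, oxygen on C1 (CNP0207547.1) | COc1ccc2c(c1)O[C@@H]1c3c(cc(O)c4c3OC(C)(C)CC4)OC[C@H]21 | target

**Step count and risks**
Total: 13 steps. Longest linear sequence: 12 steps (steps 1–9 and 11–13, from 1 to 27); step 10 is a one-step side branch.

Steps most likely to fail:

1. Step 11 (benzannulation). The vinylketene may be captured by the newly formed phenol (aryl ester formation) instead of by the alkyne, the electron-rich chroman may degrade under irradiation, and the volatile alkyne may be lost before it reacts. The fallback separates ketene formation from light and from the annulation; it sets out from 16 and returns at 24. Wolff rearrangement of 16 in the dark (PhCO2Ag, Et3N, THF/H2O, ultrasound; the Arndt–Eistert homologation, in which water traps 20 at once) should give the homologous (3E)-4-Chr-but-3-enoic acid F1. Oxalyl chloride with catalytic DMF converts it into (3E)-4-Chr-but-3-enoyl chloride F2. Slow addition of Et3N to F2 and an excess of 19 in CH2Cl2 at 0 °C regenerates 20 by dehydrochlorination at a low stationary concentration, [2+2] addition gives 21, and heating at 80 °C takes 21 through 22 and 23 to 24.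

2. Step 13 (ring C closure). Dehydrogenation may take place at the benzylic carbon of ring E (ortho-quinone methide, then chromene) instead of at C10, and the product phenol may be oxidised further. The fallback uses up both benzylic positions on purpose and then restores ring E; it sets out from 24 and returns at 27. Excess DDQ (about 2.2 equiv, 1,4-dioxane, rt to 60 °C) acts on the silyl ether: hydride abstraction at C10 with capture by the 2'-hydroxyl closes ring C, and ring E is dehydrogenated to the 2H-chromene, giving the ring E-dehydro pterocarpan silyl ether F3. Homogeneous hydrogenation (RhCl(PPh3)3, H2, benzene/EtOH) saturates only the cis-disubstituted alkene of ring E without hydrogenolysis of the benzylic C11a–O bond and gives the pterocarpan silyl ether F4. Bu4NF/AcOH then releases 27.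

3. Step 1 (mono-silylation). Silylation may spread over the ortho and para hydroxyls or run on to bis-silyl ethers. The fallback moves the silylation behind the chromenylation, where only one hydroxyl is free of chelation; it sets out from 1 and returns at 5. Chromenylation of unprotected 1 with 3 (ethylenediammonium diacetate, toluene, 80 °C) gives 5,7-dihydroxy-2,2-dimethyl-2H-chromene-8-carbaldehyde F5, which is separated by chromatography from its regioisomer 5,7-dihydroxy-2,2-dimethyl-2H-chromene-6-carbaldehyde F6. In F5 the 7-hydroxyl is chelated to the aldehyde and the 5-hydroxyl is not, so TIPSCl/imidazole should silylate the 5-hydroxyl only and give 5.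

**Further compounds**
F1 | step 11 | (3E)-4-Chr-but-3-enoic acid | OC(=O)C/C=C/[C@@H]1Cc2c(cc(O[Si](C(C)C)(C(C)C)C(C)C)c3CCC(C)(C)Oc23)OC1
F2 | step 11 | (3E)-4-Chr-but-3-enoyl chloride | ClC(=O)C/C=C/[C@@H]1Cc2c(cc(O[Si](C(C)C)(C(C)C)C(C)C)c3CCC(C)(C)Oc23)OC1
F3 | step 13 | (6aS,11aS)-9-methoxy-3-[(triisopropylsilyl)oxy]pterocarpan with a 2,2-dimethyl-2H-pyran ring fused at C1–C2, oxygen on C1 | COc1ccc2c(c1)O[C@@H]1c3c(cc(O[Si](C(C)C)(C(C)C)C(C)C)c4c3OC(C)(C)C=C4)OC[C@H]21
F4 | step 13 | (6aS,11aS)-9-methoxy-3-[(triisopropylsilyl)oxy]pterocarpan with a 2,2-dimethyl-3,4-dihydro-2H-pyran ring fused at C1–C2, oxygen on C1 | COc1ccc2c(c1)O[C@@H]1c3c(cc(O[Si](C(C)C)(C(C)C)C(C)C)c4c3OC(C)(C)CC4)OC[C@H]21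
F5 | step 1 | 5,7-dihydroxy-2,2-dimethyl-2H-chromene-8-carbaldehyde | O=Cc1c(O)cc(O)c2C=CC(C)(C)Oc12
F6 | step 1 | 5,7-dihydroxy-2,2-dimethyl-2H-chromene-6-carbaldehyde | O=Cc1c(O)cc2OC(C)(C)C=Cc2c1O
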